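**Retrosynthetic overview**
1. The isoflavone comes from loss of water across C2–C3 of a 3-hydroxyisoflavanone, so no stereocentre survives.
2. The 3-hydroxyisoflavanone is cut at C3–C4. A formyl carbon, turned into a carbene-bound acyl anion (Breslow enaminol), attacks an aryl ketone carbonyl in an intramolecular crossed benzoin reaction.
3. The keto-aldehyde is cut at the O1–C2 bond, giving a salicylaldehyde and a phenacyl bromide (Williamson etherification).
4. The salicylaldehyde comes from ortho-formylation of 2,3,4-trimethoxyphenol, which comes from Dakin oxidation of 2,3,4-trimethoxybenzaldehyde.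
5. Ring order: rings A and B are bought as arenes. Ring C (the pyranone) is the only ring formed, and it closes in the key step.

Assumption: the target is achiral (no stereocentre, stereogenic axis or stereogenic double bond), so there is no enantiomer to select and the SMILES is taken as drawn.

**Route**

Step 1
Reactants: 1 2,3,4-trimethoxybenzaldehyde
Product: 3 2,3,4-trimethoxyphenol, via 2,3,4-trimethoxyphenyl formate 2 (not isolated)
Conditions: 30% aq H2O2 (1.3 equiv), H2SO4 (cat.), MeOH, rt
Reagents that add atoms: hydrogen peroxide, OO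
Why: In this acid-catalysed Dakin oxidation (Baeyer–Villiger type), the aryl group carrying ortho and para methoxy donors migrates from the peroxy-hemiacetal much faster than hydride, formate 2 is methanolysed in the same flask, and no stereocentre is formed.

Step 2
Reactants: 3 2,3,4-trimethoxyphenol
Product: 4 2-hydroxy-3,4,5-trimethoxybenzaldehyde
Conditions: MgCl2 (2 equiv), Et3N (2 equiv), (CH2O)n (3 equiv), MeCN, reflux; then 1 M HCl
Reagents that add atoms: paraformaldehyde (reacts as formaldehyde), C=O
Why: In this Casnati–Skattebøl ortho-formylation the magnesium phenoxide delivers formaldehyde through a six-membered chelate to the only free ortho carbon, a second formaldehyde oxidises the resulting benzylic alkoxide by hydride transfer, and no stereocentre is formed.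

Step 3
Reactants: 4 2-hydroxy-3,4,5-trimethoxybenzaldehyde; 5 2-bromo-1-(3,4,5-trimethoxyphenyl)ethan-1-one
Product: 6 3,4,5-trimethoxy-2-[2-oxo-2-(3,4,5-trimethoxyphenyl)ethoxy]benzaldehyde
Conditions: K2CO3 (1.2 equiv), DMF, 0 °C to rt
Reagents that add atoms: none
Why: In this Williamson ether synthesis (SN2) the acidic salicylaldehyde OH is fully deprotonated by K2CO3, and the alpha-bromoketone is reactive enough to be consumed at or below rt, below the temperature at which aldol cyclisation of 6 to a 2-aroylbenzofuran (Rap–Stoermer pathway) sets in.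

Step 4 (key step)
Reactants: 6 3,4,5-trimethoxy-2-[2-oxo-2-(3,4,5-trimethoxyphenyl)ethoxy]benzaldehyde
Product: 10 6,7,8-trimethoxy-3-(3,4,5-trimethoxyphenyl)-4H-chromen-4-one (target), via Breslow enaminol 7 (not isolated), via rac-3-hydroxyisoflavanone 8 (not isolated), via chlorosulfite ester 9 (not isolated)
Conditions: 2-(pentafluorophenyl)-6,7-dihydro-5H-pyrrolo[2,1-c][1,2,4]triazol-2-ium tetrafluoroborate (10 mol %), Et3N (20 mol %), degassed CH2Cl2, Ar, rt; then pyridine (6 equiv), SOCl2 (2 equiv), 0 °C to rt
Reagents that add atoms: none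
Why: Proposed new method: this is a one-pot merger of a carbene-catalysed intramolecular crossed aldehyde–ketone benzoin reaction (closest known type: cyclisation of 2-(2-oxoalkoxy)benzaldehydes to 3-hydroxychroman-4-ones) with a SOCl2/pyridine dehydration (closest known type: dehydrohalogenation of 3-halochroman-4-ones to chromones), in which the carbene adds to the formyl group and a proton shift gives Breslow enaminol 7, whose former carbonyl carbon is now nucleophilic (acyl anion equivalent) and attacks the tethered, inductively activated aryl ketone carbonyl in a 6-exo-trig closure, so that two natively electrophilic carbons become the C4–C3 bond of ring C while the weak amine base keeps the competing aldol path slow; the C3 stereocentre of 8 forms as a racemate under the achiral catalyst, which is harmless because E2 elimination of chlorosulfite 9 across C2–C3, driven by formation of the conjugated 4-pyranone, erases it.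

**Compound list**
1 | 2,3,4-trimethoxybenzaldehyde | COc1ccc(C=O)c(OC)c1OC | starting material
2 | 2,3,4-trimethoxyphenyl formate | COc1ccc(OC=O)c(OC)c1OC | intermediate
3 | 2,3,4-trimethoxyphenol | COc1ccc(O)c(OC)c1OC | intermediate
4 | 2-hydroxy-3,4,5-trimethoxybenzaldehyde | COc1cc(C=O)c(O)c(OC)c1OC | intermediate
5 | 2-bromo-1-(3,4,5-trimethoxyphenyl)ethan-1-one | COc1cc(C(=O)CBr)cc(OC)c1OC | starting material
6 | 3,4,5-trimethoxy-2-[2-oxo-2-(3,4,5-trimethoxyphenyl)ethoxy]benzaldehyde | COc1cc(C=O)c(OCC(=O)c2cc(OC)c(OC)c(OC)c2)c(OC)c1OC | intermediate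
7 | Breslow enaminol of 6: the former formyl carbon is C(OH)=C bonded to C3 of the 2-(pentafluorophenyl)-6,7-dihydro-5H-pyrrolo[2,1-c][1,2,4]triazol-3-ylidene unit, double-bond geometry undefined | COc1cc(C(O)=C2N(c3c(F)c(F)c(F)c(F)c3F)N=C3CCCN23)c(OCC(=O)c2cc(OC)c(OC)c(OC)c2)c(OC)c1OC | intermediate
8 | rac-3-hydroxy-6,7,8-trimethoxy-3-(3,4,5-trimethoxyphenyl)chroman-4-one | COc1cc(C2(O)COc3c(OC)c(OC)c(OC)cc3C2=O)cc(OC)c1OC | intermediate
9 | rac-6,7,8-trimethoxy-4-oxo-3-(3,4,5-trimethoxyphenyl)chroman-3-yl chlorosulfite | COc1cc(C2(OS(=O)Cl)COc3c(OC)c(OC)c(OC)cc3C2=O)cc(OC)c1OC | intermediate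
10 | 6,7,8-trimethoxy-3-(3,4,5-trimethoxyphenyl)-4H-chromen-4-one (achiral) | COc1cc(-c2coc3c(OC)c(OC)c(OC)cc3c2=O)cc(OC)c1OC | target

**Total step count:** 4. **Longest linear sequence:** 4 (1 to 3 to 4 to 6 to 10; compound 5 enters at step 3).

**Steps most likely to fail, each with one fallback**

Step 4. The risks are as follows.
- Base-induced aldol cyclisation of 6 may outrun carbene addition to the electron-rich, ortho-substituted aldehyde.
- The benzoin closure onto an aryl ketone may stay incomplete.
- The elimination may stall.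

The fallback sets out from 3 and comes back at 10. It makes the C3–aryl bond instead of C3–C4, using an enolonium equivalent. C-acetylation of 3 (Ac2O, BF3·OEt2, 90 °C, Fries type) gives 1-(2-hydroxy-3,4,5-trimethoxyphenyl)ethan-1-one F1. Claisen–Schmidt condensation with purchased 3,4,5-trimethoxybenzaldehyde (KOH, EtOH, rt) gives (E)-1-(2-hydroxy-3,4,5-trimethoxyphenyl)-3-(3,4,5-trimethoxyphenyl)prop-2-en-1-one F2. NaOAc in refluxing EtOH closes F2 by oxa-Michael addition to rac-6,7,8-trimethoxy-2-(3,4,5-trimethoxyphenyl)chroman-4-one F3, which also masks the oxidisable phenol. PhI(OH)OTs in refluxing MeCN traps the enol of F3 on trivalent iodine as rac-6,7,8-trimethoxy-3-[phenyl(tosyloxy)-λ3-iodanyl]-2-(3,4,5-trimethoxyphenyl)chroman-4-one F4. In F4 the alpha carbon is electrophilic, so the electron-rich aryl ring migrates from C2 to C3 through its ipso carbon. Proton loss from the resulting C2 oxocarbenium ion gives 10.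

Step 3. The risk is that ether 6 cyclises under the carbonate conditions to the 2-aroylbenzofuran. The fallback sets out from 5, takes up 4, and comes back at 6. It forms the ether by redox condensation without base. HCO2Na in aqueous EtOH at reflux displaces bromide from 5 to give 2-oxo-2-(3,4,5-trimethoxyphenyl)ethyl formate F5. F5 hydrolyses in the same pot to 2-hydroxy-1-(3,4,5-trimethoxyphenyl)ethan-1-one F6. A Mitsunobu reaction of F6 with phenol 4 (PPh3, DIAD, THF, 0 °C to rt) then gives 6 under essentially neutral conditions.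

Step 2. The risks are sluggish formylation of the crowded, very electron-rich phenol, or its O-methoxymethylation on long heating. The fallback sets out from 3 and comes back at 4. It replaces the electrophilic substitution with directed ortho-metalation. MOMCl and i-Pr2NEt in CH2Cl2 give 1,2,3-trimethoxy-4-(methoxymethoxy)benzene F7. Treatment with n-BuLi/TMEDA in THF (−78 to 0 °C) lithiates next to the stronger OMOM director, and a DMF quench gives 3,4,5-trimethoxy-2-(methoxymethoxy)benzaldehyde F8. HCl in MeOH at 40 °C removes the acetal and returns 4.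

**Further compounds**
F1 | step 4 | 1-(2-hydroxy-3,4,5-trimethoxyphenyl)ethan-1-one | COc1cc(C(C)=O)c(O)c(OC)c1OC
F2 | step 4 | (E)-1-(2-hydroxy-3,4,5-trimethoxyphenyl)-3-(3,4,5-trimethoxyphenyl)prop-2-en-1-one | COc1cc(C(=O)/C=C/c2cc(OC)c(OC)c(OC)c2)c(O)c(OC)c1OC
F3 | step 4 | rac-6,7,8-trimethoxy-2-(3,4,5-trimethoxyphenyl)chroman-4-one | COc1cc(C2CC(=O)c3cc(OC)c(OC)c(OC)c3O2)cc(OC)c1OC
F4 | step 4 | rac-6,7,8-trimethoxy-3-[phenyl(tosyloxy)-λ3-iodanyl]-2-(3,4,5-trimethoxyphenyl)chroman-4-one (diastereomer mixture, C3 epimerisable) | COc1cc(C2Oc3c(OC)c(OC)c(OC)cc3C(=O)C2I(c2ccccc2)OS(=O)(=O)c2ccc(C)cc2)cc(OC)c1OC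
F5 | step 3 | 2-oxo-2-(3,4,5-trimethoxyphenyl)ethyl formate | COc1cc(C(=O)COC=O)cc(OC)c1OC
F6 | step 3 | 2-hydroxy-1-(3,4,5-trimethoxyphenyl)ethan-1-one | COc1cc(C(=O)CO)cc(OC)c1OC
F7 | step 2 | 1,2,3-trimethoxy-4-(methoxymethoxy)benzene | COCOc1ccc(OC)c(OC)c1OC
F8 | step 2 | 3,4,5-trimethoxy-2-(methoxymethoxy)benzaldehyde | COCOc1c(C=O)cc(OC)c(OC)c1OC
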